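**Strategy**

The cyclohexenone ring is disconnected at C3–C4, and C1–C2–C3 plus the first chain carbon are recognised as an acyl-allene. Ring carbons C1, C4, C5 and C6 are stored as a cyclobutanol; C2, C3 and chain carbon C1' as a 1,3-disubstituted allene. The precursor, 1-(henicosa-1,2-dienyl)cyclobutan-1-ol, is an isomer of the target. A Rh(I)-catalysed β-carbon elimination opens the strained four-membered ring, the resulting alkyl-rhodium inserts the allene, and protonation delivers the enone. One operation enlarges the ring by two carbons (4→6) and creates the ketone, the conjugated C2=C3 double bond and the CH2 that starts the nonadecyl chain. The allene comes from an alkyne–aldehyde allenation.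

Key step: step 3

Remark on the chemistry: the target has no stereocentre and its only double bond lies in the ring, so it is achiral and the SMILES describes a single compound. No enantioselective step is needed, and the chiral intermediates (propargylic amine, allene) are used as racemates. Both starting materials are taken as catalogue compounds.

**Route**

Step 1
Reactants: 1 nonadecan-1-ol
Product: 2 nonadecanal
Conditions: TEMPO (10 mol %), PhI(OAc)2 (1.1 equiv), CH2Cl2, rt
Reagents that add atoms: none
Why: Oxoammonium (TEMPO/PhI(OAc)2) oxidation of a primary alcohol should stop at the aldehyde in anhydrous CH2Cl2, because no aldehyde hydrate is present to be oxidised further.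

Step 2
Reactants: 2 nonadecanal; 3 1-ethynylcyclobutan-1-ol
Product: 5 rac-1-(henicosa-1,2-dien-1-yl)cyclobutan-1-ol, via propargylic amine 4 (not isolated)
Conditions: morpholine (1.4 equiv), ZnI2 (0.8 equiv), toluene, 130 °C, sealed tube
Reagents that add atoms: none
Why: In this Crabbé-type allenation of a terminal alkyne, the zinc acetylide of 3 adds to the iminium ion from 2 and morpholine to give 4, and zinc-promoted intramolecular 1,5-hydride transfer from an N–CH2 group to the alkyne with loss of the cyclic imine should give the 1,3-disubstituted allene as a racemate, the free tertiary alcohol being tolerated and morpholine acting as a traceless hydride donor.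

Step 3
Reactants: 5 rac-1-(henicosa-1,2-dien-1-yl)cyclobutan-1-ol
Product: 6 3-nonadecylcyclohex-2-en-1-one
Conditions: [Rh(OH)(cod)]2 (2.5 mol %), rac-BINAP (6 mol %), toluene, 90 °C
Reagents that add atoms: none
Why: The Rh(I) hydroxide converts the tertiary alcohol of 5 into a rhodium cyclobutanolate, strain-driven β-carbon elimination cleaves one of the two equivalent C1–C2 bonds of the four-membered ring to unmask the ketone and a primary 4-oxoalkyl-rhodium, migratory insertion of the tethered allene at its central carbon closes the ring, and the resulting rhodium dienolate (oxa-π-allyl) is protonated at the exocyclic γ-carbon by the next molecule of 5, which releases 6 and regenerates the alkoxide. The closest known reaction type is the Rh(I)-catalysed β-carbon elimination and ring expansion of 1-allenyl tert-cyclobutanols to cyclohex-2-enones. The six-membered ring closes by a 6-exo carbometalation of the distal allene C=C with bond formation at the sp carbon, the carbinol carbon and the three ring CH2 groups becoming C1 and C4–C6 and the two proximal allene carbons becoming C2 and C3. No stereocentre is formed, the allene axis of racemic 5 is destroyed, and as the step is an isomerisation every atom of 5 is kept in 6. The step needs ring C–C cleavage instead of loss of the allenyl group, and insertion faster than β-hydride elimination of the alkyl-rhodium; ring strain secures the first, and the electron-poor allenyl ketone held within reach of the metal by the three-carbon tether, supported by a chelating bisphosphine that leaves little room for an open site, secures the second. The conjugated C2=C3 position is also the thermodynamic one, so reversible dienolate formation under the basic conditions can only lead to 6.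

**Compound list**

1 | nonadecan-1-ol | CCCCCCCCCCCCCCCCCCCO | starting material
2 | nonadecanal | CCCCCCCCCCCCCCCCCCC=O | intermediate
3 | 1-ethynylcyclobutan-1-ol | C#CC1(O)CCC1 | starting material
4 | rac-1-[3-(morpholin-4-yl)henicos-1-yn-1-yl]cyclobutan-1-ol | CCCCCCCCCCCCCCCCCCC(N1CCOCC1)C#CC1(O)CCC1 | intermediate (not isolated)
5 | rac-1-(henicosa-1,2-dien-1-yl)cyclobutan-1-ol | CCCCCCCCCCCCCCCCCCC=C=CC1(O)CCC1 | intermediate
6 | 3-nonadecylcyclohex-2-en-1-one | CCCCCCCCCCCCCCCCCCCC1=CC(=O)CCC1 | target

**Step count**

Total steps: 3. Longest linear sequence: 3 (1 → 2 → 5 → 6).

**Steps most likely to fail**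

Step 3 (key step). The risk is β-hydride elimination of the primary alkyl-rhodium intermediate followed by chain walking, which would divert the opened cyclobutanol to acyclic unsaturated ketones; oligomerisation of the allene on rhodium is a second risk. The fallback sets out from 2 and returns to the route at 6, and enlarges a cyclopentane by one carbon instead. Crossed aldol condensation of nonadecanal 2 with an excess of cyclopentanone (NaOH, EtOH) should give (E)-2-nonadecylidenecyclopentan-1-one F1. Rh-catalysed 1,4-hydrosilylation (Et3SiH, RhCl(PPh3)3) should give regiospecifically the tetrasubstituted silyl enol ether triethyl[(2-nonadecylcyclopent-1-en-1-yl)oxy]silane F2. Furukawa-type Simmons–Smith cyclopropanation (Et2Zn, CH2I2, CH2Cl2, 0 °C) should give rac-triethyl[(5-nonadecylbicyclo[3.1.0]hexan-1-yl)oxy]silane F3. FeCl3 in DMF should open the bond shared by the two rings through the tertiary β-keto radical to rac-3-chloro-3-nonadecylcyclohexan-1-one F4, and NaOAc in refluxing MeOH should eliminate HCl to give 6.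

Step 2. The risk is Lewis-acid-promoted decomposition of the strained tertiary propargylic and allenylic alcohols at 130 °C (semipinacol ring enlargement, cycloisomerisation of the α-allenol) and self-condensation of the enolisable aldehyde through its enamine. The fallback sets out from 2 and 3 and returns at 5. The dilithio derivative of 3 (n-BuLi, 2 equiv, THF, −78 °C) should add to 2 to give rac-1-(3-hydroxyhenicos-1-yn-1-yl)cyclobutan-1-ol F5. A Mitsunobu reaction with 2-nitrobenzenesulfonohydrazide (PPh3, DEAD, THF, −15 °C) should touch only the secondary alcohol and give rac-N-[1-(1-hydroxycyclobutyl)henicos-1-yn-3-yl]-2-nitrobenzenesulfonohydrazide F6. On warming to room temperature this should lose the sulfinic acid to give the propargylic diazene rac-1-(3-diazenylhenicos-1-yn-1-yl)cyclobutan-1-ol F7, which should expel N2 in a retro-ene reaction to give allene 5 (Myers allene synthesis), without heat or Lewis acid.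

Step 1. The risk is over-oxidation to the carboxylic acid and condensation of the product aldehyde with unreacted alcohol (hemiacetal, then ester), favoured by slow dissolution of the waxy alcohol. The fallback sets out from 1 and returns at 2. An Appel reaction (CBr4, PPh3, CH2Cl2) should give 1-bromononadecane F8. Ganem oxidation (Me3NO, DMSO, rt) should displace bromide to give trimethyl(nonadecyloxy)ammonium bromide F9, which should eliminate trimethylamine (as its hydrobromide) to give 2. The aldehyde is then formed by elimination and never meets an oxidant that could take it further.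

**Further compounds**

F1 | step 3 | (E)-2-nonadecylidenecyclopentan-1-one | CCCCCCCCCCCCCCCCCC/C=C1\CCCC1=O
F2 | step 3 | triethyl[(2-nonadecylcyclopent-1-en-1-yl)oxy]silane | CCCCCCCCCCCCCCCCCCCC1=C(O[Si](CC)(CC)CC)CCC1
F3 | step 3 | rac-triethyl[(5-nonadecylbicyclo[3.1.0]hexan-1-yl)oxy]silane | CCCCCCCCCCCCCCCCCCCC12CC1(O[Si](CC)(CC)CC)CCC2
F4 | step 3 | rac-3-chloro-3-nonadecylcyclohexan-1-one | CCCCCCCCCCCCCCCCCCCC1(Cl)CC(=O)CCC1
F5 | step 2 | rac-1-(3-hydroxyhenicos-1-yn-1-yl)cyclobutan-1-ol | CCCCCCCCCCCCCCCCCCC(O)C#CC1(O)CCC1
F6 | step 2 | rac-N-[1-(1-hydroxycyclobutyl)henicos-1-yn-3-yl]-2-nitrobenzenesulfonohydrazide | CCCCCCCCCCCCCCCCCCC(N(N)S(=O)(=O)c1ccccc1[N+](=O)[O-])C#CC1(O)CCC1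
F7 | step 2 | rac-1-(3-diazenylhenicos-1-yn-1-yl)cyclobutan-1-ol | CCCCCCCCCCCCCCCCCCC(N=N)C#CC1(O)CCC1
F8 | step 1 | 1-bromononadecane | CCCCCCCCCCCCCCCCCCCBr
F9 | step 1 | trimethyl(nonadecyloxy)ammonium bromide | C[N+](C)(C)OCCCCCCCCCCCCCCCCCCC.[Br-]
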